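**Plan**

1. Numbering used (eremophilane): ring A = C1–C5 + C10 (C3 ester, C4 and C5 methyls); ring B = C5–C10 (C6=C7 enone, C8 ketone, C10 carbinol); side chain C11 (methyl C13, acid C12) on C7.
2. Cuts, in retrosynthetic order: C3–O angelate; C3 carbinol to ketone (dioxolane); C9–C10 (retro-aldol) together with the C6=C7 alkene, traced back to a γ-lactone between C12 and C6 (retro-E1cB); C6–C7 (aldol); C5–C6 and C4–methyl (conjugate addition/hydroxymethylation).
3. Forward: ring A is completed first as a keto aldehyde; the C7–C9/C11–C13 chain is joined by Mukaiyama aldol and lactonisation; ring B is closed last by one base-mediated cascade; C3 is then reduced and acylated.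
4. Enabling feature: ring B is a β-ketol (C10–OH, C9H2, C8=O) and its enone carbon C6 lies 1,4 to the C12 carboxyl. A C6–O–C12 lactone can therefore hold the alkene as a β-acyloxy ketone, shield C11, and release enone, acid and ring in one event whatever the lactone configuration.
5. Stereochemistry: C4 from ligand-controlled methyl addition; C5 from anti capture of the enolate; C11 from the chiral pool; C10 from cis-selective, reversible ketolisation; C3 from equatorial hydride attack; (Z)-angelate from angelic acid.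

Key step: step 8

Assumption: the sense of induction of the copper–Josiphos catalyst in step 3 is set by the choice of ligand enantiomer; the enantiomer that gives the (6R) centre is used.

**Route**

Step 1
Reactants: 1 1,4-dioxaspiro[4.5]dec-6-en-8-one
Product: 2 7-iodo-1,4-dioxaspiro[4.5]dec-6-en-8-one
Conditions: I2, pyridine, CH2Cl2, 0 °C → rt
Reagents that add atoms: iodine, II
Why: α-Iodination of a cyclic enone by the iodine–pyridine addition–elimination sequence is general for 4,4-disubstituted cyclohexenones and leaves the dioxolane untouched.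

Step 2
Reactants: 2 7-iodo-1,4-dioxaspiro[4.5]dec-6-en-8-one
Product: 3 7-methyl-1,4-dioxaspiro[4.5]dec-6-en-8-one
Conditions: MeB(OH)2, Pd(dppf)Cl2 (5 mol %), K3PO4, dioxane–H2O, 80 °C
Reagents that add atoms: methylboronic acid, CB(O)O
Why: Suzuki–Miyaura coupling of the α-iodoenone installs the α-methyl group that becomes the angular methyl and fixes the regiochemistry of the enolate formed in step 3.

Step 3
Reactants: 3 7-methyl-1,4-dioxaspiro[4.5]dec-6-en-8-one
Product: 5 (6R,7S)-7-(hydroxymethyl)-6,7-dimethyl-1,4-dioxaspiro[4.5]decan-8-one, via magnesium enolate 4 (not isolated)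
Conditions: MeMgBr, CuBr·SMe2 (5 mol %), Josiphos-type ferrocenyl diphosphine (6 mol %), t-BuOMe, −78 °C; then CH2O (monomer in THF), −78 °C; aq. NH4Cl
Reagents that add atoms: methylmagnesium bromide, C[Mg]Br; formaldehyde, C=O
Why: Copper-catalysed enantioselective conjugate addition of the Grignard reagent sets the methyl-bearing centre (C4) under ligand control and gives the tetrasubstituted enolate regiospecifically; aldol capture by formaldehyde should occur anti to the new methyl, so the two methyls end up cis at the quaternary centre (C5).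

Step 4
Reactants: 5 (6R,7S)-7-(hydroxymethyl)-6,7-dimethyl-1,4-dioxaspiro[4.5]decan-8-one
Product: 6 (6R,7S)-6,7-dimethyl-8-oxo-1,4-dioxaspiro[4.5]decane-7-carbaldehyde
Conditions: Dess–Martin periodinane, NaHCO3, CH2Cl2, 0 °C → rt
Reagents that add atoms: none
Why: Buffered Dess–Martin oxidation of the primary alcohol should give the non-enolisable β-keto aldehyde without retro-aldol loss of the one-carbon unit.

Step 5
Reactants: 7 methyl (2S)-3-bromo-2-methylpropanoate
Product: 9 methyl (2R)-2-methyl-4-oxopentanoate, via organozinc bromide 8 (not isolated)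
Conditions: Zn, LiCl, THF, 50 °C; then AcCl, Pd(PPh3)4 (2 mol %), 0 °C → rt
Reagents that add atoms: acetyl chloride, CC(=O)Cl
Why: Zinc insertion into the primary bromide followed by palladium-catalysed Negishi acylation forms the methyl ketone without touching the stereocentre, which is β to zinc and never enolised (the descriptor changes from S to R by priority only).

Step 6
Reactants: 9 methyl (2R)-2-methyl-4-oxopentanoate
Product: 10 methyl (2R,3Z)-2-methyl-4-(trimethylsilyloxy)pent-3-enoate
Conditions: Me3SiCl, NaI, Et3N, MeCN, rt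
Reagents that add atoms: chlorotrimethylsilane, C[Si](C)(C)Cl
Why: Silylation under equilibrating conditions (iodotrimethylsilane formed in the flask) favours the more substituted internal enol silane of a methyl alkyl ketone, which fixes C7 as the carbon that bonds to the aldehyde; triethylamine does not enolise the ester stereocentre.

Step 7
Reactants: 6 (6R,7S)-6,7-dimethyl-8-oxo-1,4-dioxaspiro[4.5]decane-7-carbaldehyde; 10 methyl (2R,3Z)-2-methyl-4-(trimethylsilyloxy)pent-3-enoate
Product: 12 (3R)-4-acetyl-5-[(6R,7S)-6,7-dimethyl-8-oxo-1,4-dioxaspiro[4.5]decan-7-yl]-3-methyloxolan-2-one (mixture at lactone C4 and C5), via hydroxy ester 11 (not isolated)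
Conditions: BF3·OEt2, CH2Cl2, −78 °C; aq. NaHCO3; then PPTS (cat.), toluene, 60 °C
Reagents that add atoms: none
Why: A Mukaiyama aldol addition joins the fragments at the aldehyde only (ring ketone and dioxolane should be inert to BF3·OEt2 at low temperature) and the γ-hydroxy ester then lactonises under mild acid; the two new centres are left as a mixture on purpose, since step 8 erases both.

Step 8
Reactants: 12 (3R)-4-acetyl-5-[(6R,7S)-6,7-dimethyl-8-oxo-1,4-dioxaspiro[4.5]decan-7-yl]-3-methyloxolan-2-one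
Product: 14 (2R)-2-[(4aS,8R,8aR)-7,7-(ethylenedioxy)-4a-hydroxy-8,8a-dimethyl-3-oxo-3,4,4a,5,6,7,8,8a-octahydronaphthalen-2-yl]propanoic acid, via enone carboxylate 13 (not isolated)
Conditions: KOtBu (3 equiv), PhSH (10 mol %), t-BuOH–THF, −20 → 0 °C; aq. KHSO4
Reagents that add atoms: none
Why: tert-Butoxide removes the C7–H α to the acetyl group and the enolate expels the lactone carboxylate (E1cB), so every lactone diastereomer gives the same (E/Z)-enone carboxylate 13; thiolate (and the internal carboxylate) adds reversibly to C6 and interconverts the alkene isomers, and only the Z isomer, whose methyl ketone can reach the ring A carbonyl, is drained by aldol addition of its C9 enolate to C10 (a lactone that ketolises before it eliminates converges on the same product). The closest known reaction types are the ring-opening elimination of paraconic lactones in the Stobbe condensation and the ketol stage of the Robinson annulation. Ring B closes in the 6-(enolendo)-exo-trig mode. The new C10 carbinol centre is controlled by the quaternary C5: axial attack on the chair ring A ketone by the equatorial C5 side arm should give the cis-fused ketol (OH cis to the angular methyl), and the reversible aldol returns any trans-ketol to 13. C11 should not scramble because the more acidic C7–H reacts first and the carboxylate then disfavours enolisation at C11; elimination can only go towards C6=C7 because the leaving group sits on C6; the bridged aldol of the C1 enolate onto C8 is reversible and only the fused product keeps the conjugated enone. β-Elimination of the tertiary hydroxyl is held back by low temperature and short reaction time.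

Step 9
Reactants: 14 (2R)-2-[(4aS,8R,8aR)-7,7-(ethylenedioxy)-4a-hydroxy-8,8a-dimethyl-3-oxo-3,4,4a,5,6,7,8,8a-octahydronaphthalen-2-yl]propanoic acid
Product: 15 prop-2-en-1-yl (2R)-2-[(4aS,8R,8aR)-7,7-(ethylenedioxy)-4a-hydroxy-8,8a-dimethyl-3-oxo-3,4,4a,5,6,7,8,8a-octahydronaphthalen-2-yl]propanoate
Conditions: allyl bromide, KHCO3, DMF, rt
Reagents that add atoms: allyl bromide, C=CCBr
Why: Carboxylate O-alkylation masks the acid for the acylation in step 12, and bicarbonate is too weak to enolise C11 or to trigger retro-aldol of the ketol.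

Step 10
Reactants: 15 prop-2-en-1-yl (2R)-2-[(4aS,8R,8aR)-7,7-(ethylenedioxy)-4a-hydroxy-8,8a-dimethyl-3-oxo-3,4,4a,5,6,7,8,8a-octahydronaphthalen-2-yl]propanoate
Product: 16 prop-2-en-1-yl (2R)-2-[(4aS,8R,8aR)-4a-hydroxy-8,8a-dimethyl-3,7-dioxo-3,4,4a,5,6,7,8,8a-octahydronaphthalen-2-yl]propanoate
Conditions: PPTS, acetone–H2O, 45 °C
Reagents that add atoms: water, O
Why: Mild acid-catalysed ketal hydrolysis unmasks the C3 ketone while the tertiary ketol and allyl ester should survive; the C4 methyl stays in its more stable equatorial position next to the new ketone.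

Step 11
Reactants: 16 prop-2-en-1-yl (2R)-2-[(4aS,8R,8aR)-4a-hydroxy-8,8a-dimethyl-3,7-dioxo-3,4,4a,5,6,7,8,8a-octahydronaphthalen-2-yl]propanoate
Product: 17 prop-2-en-1-yl (2R)-2-[(4aS,7S,8R,8aR)-4a,7-dihydroxy-8,8a-dimethyl-3-oxo-3,4,4a,5,6,7,8,8a-octahydronaphthalen-2-yl]propanoate
Conditions: LiBH(s-Bu)3 (L-Selectride), THF, −78 °C; aq. NH4Cl
Reagents that add atoms: none
Why: The bulky hydride should attack the saturated ketone from the equatorial direction, anti to the axial angular methyl (1,3 to C3), giving the axial alcohol cis to both methyls, and should reduce this ketone much faster than the α-substituted enone whose β-carbon is neopentyl.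

Step 12
Reactants: 17 prop-2-en-1-yl (2R)-2-[(4aS,7S,8R,8aR)-4a,7-dihydroxy-8,8a-dimethyl-3-oxo-3,4,4a,5,6,7,8,8a-octahydronaphthalen-2-yl]propanoate; 18 angelic acid [(2Z)-2-methylbut-2-enoic acid]
Product: 20 prop-2-en-1-yl (2R)-2-[(4aS,7S,8R,8aR)-4a-hydroxy-8,8a-dimethyl-7-{[(2Z)-2-methylbut-2-enoyl]oxy}-3-oxo-3,4,4a,5,6,7,8,8a-octahydronaphthalen-2-yl]propanoate, via mixed anhydride 19 (not isolated)
Conditions: 18, 2,4,6-trichlorobenzoyl chloride, Et3N, toluene, rt; then 17, toluene, 80 °C
Reagents that add atoms: none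
Why: Yamaguchi-type esterification through the mixed anhydride, without a nucleophilic catalyst, should acylate the hindered secondary alcohol at the less hindered angeloyl carbonyl, keep the (Z) geometry and leave the tertiary alcohol untouched.

Step 13
Reactants: 20 prop-2-en-1-yl (2R)-2-[(4aS,7S,8R,8aR)-4a-hydroxy-8,8a-dimethyl-7-{[(2Z)-2-methylbut-2-enoyl]oxy}-3-oxo-3,4,4a,5,6,7,8,8a-octahydronaphthalen-2-yl]propanoate
Product: 21 (2R)-2-[(4aS,7S,8R,8aR)-4a-hydroxy-8,8a-dimethyl-7-{[(2Z)-2-methylbut-2-enoyl]oxy}-3-oxo-3,4,4a,5,6,7,8,8a-octahydronaphthalen-2-yl]propanoic acid (CNP0307859.1)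
Conditions: Pd(PPh3)4 (5 mol %), morpholine, THF, rt; dilute aq. KHSO4
Reagents that add atoms: none
Why: Tsuji–Trost deallylation with zerovalent palladium and morpholine as allyl acceptor frees the acid under near-neutral conditions that should spare the angelate, the enone, the ketol and C11.

**Compound list**

1 | 1,4-dioxaspiro[4.5]dec-6-en-8-one | O=C1C=CC2(CC1)OCCO2 | starting material
2 | 7-iodo-1,4-dioxaspiro[4.5]dec-6-en-8-one | O=C1C(I)=CC2(CC1)OCCO2 | intermediate
3 | 7-methyl-1,4-dioxaspiro[4.5]dec-6-en-8-one | O=C1C(C)=CC2(CC1)OCCO2 | intermediate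
4 | bromomagnesium (6R)-6,7-dimethyl-1,4-dioxaspiro[4.5]dec-7-en-8-olate | Br[Mg]OC1=C(C)[C@@H](C)C2(OCCO2)CC1 | intermediate (not isolated)
5 | (6R,7S)-7-(hydroxymethyl)-6,7-dimethyl-1,4-dioxaspiro[4.5]decan-8-one | O=C1CCC2(OCCO2)[C@H](C)[C@@]1(C)CO | intermediate
6 | (6R,7S)-6,7-dimethyl-8-oxo-1,4-dioxaspiro[4.5]decane-7-carbaldehyde | O=C1CCC2(OCCO2)[C@H](C)[C@@]1(C)C=O | intermediate
7 | methyl (2S)-3-bromo-2-methylpropanoate | BrC[C@@H](C)C(=O)OC | starting material
8 | [(2S)-3-methoxy-2-methyl-3-oxopropyl]zinc bromide | Br[Zn]C[C@@H](C)C(=O)OC | intermediate (not isolated)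
9 | methyl (2R)-2-methyl-4-oxopentanoate | CC(=O)C[C@@H](C)C(=O)OC | intermediate
10 | methyl (2R,3Z)-2-methyl-4-(trimethylsilyloxy)pent-3-enoate | C/C(O[Si](C)(C)C)=C/[C@@H](C)C(=O)OC | intermediate
11 | methyl (2R)-3-acetyl-4-[(6R,7S)-6,7-dimethyl-8-oxo-1,4-dioxaspiro[4.5]decan-7-yl]-4-hydroxy-2-methylbutanoate (mixture at C3, C4) | O=C1CCC2(OCCO2)[C@H](C)[C@@]1(C)C(O)C(C(C)=O)[C@@H](C)C(=O)OC | intermediate (not isolated)
12 | (3R)-4-acetyl-5-[(6R,7S)-6,7-dimethyl-8-oxo-1,4-dioxaspiro[4.5]decan-7-yl]-3-methyloxolan-2-one (mixture at C4, C5) | O=C1CCC2(OCCO2)[C@H](C)[C@@]1(C)C3OC(=O)[C@H](C)C3C(C)=O | intermediate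
13 | potassium (2R)-3-acetyl-4-[(6R,7R)-6,7-dimethyl-8-oxo-1,4-dioxaspiro[4.5]decan-7-yl]-2-methylbut-3-enoate (E/Z mixture) | O=C1CCC2(OCCO2)[C@H](C)[C@@]1(C)C=C(C(C)=O)[C@@H](C)C(=O)[O-].[K+] | intermediate (not isolated)
14 | (2R)-2-[(4aS,8R,8aR)-7,7-(ethylenedioxy)-4a-hydroxy-8,8a-dimethyl-3-oxo-3,4,4a,5,6,7,8,8a-octahydronaphthalen-2-yl]propanoic acid | O1CCOC12CC[C@]3(O)CC(=O)C([C@@H](C)C(=O)O)=C[C@]3(C)[C@H]2C | intermediate
15 | prop-2-en-1-yl ester of 14 | O1CCOC12CC[C@]3(O)CC(=O)C([C@@H](C)C(=O)OCC=C)=C[C@]3(C)[C@H]2C | intermediate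
16 | prop-2-en-1-yl (2R)-2-[(4aS,8R,8aR)-4a-hydroxy-8,8a-dimethyl-3,7-dioxo-3,4,4a,5,6,7,8,8a-octahydronaphthalen-2-yl]propanoate | O=C1CC[C@]2(O)CC(=O)C([C@@H](C)C(=O)OCC=C)=C[C@]2(C)[C@H]1C | intermediate
17 | prop-2-en-1-yl (2R)-2-[(4aS,7S,8R,8aR)-4a,7-dihydroxy-8,8a-dimethyl-3-oxo-3,4,4a,5,6,7,8,8a-octahydronaphthalen-2-yl]propanoate | O[C@H]1CC[C@]2(O)CC(=O)C([C@@H](C)C(=O)OCC=C)=C[C@]2(C)[C@H]1C | intermediate
18 | angelic acid, (2Z)-2-methylbut-2-enoic acid | C/C=C(/C)C(=O)O | starting material
19 | (2Z)-2-methylbut-2-enoic 2,4,6-trichlorobenzoic anhydride | C/C=C(/C)C(=O)OC(=O)c1c(Cl)cc(Cl)cc1Cl | intermediate (not isolated)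
20 | prop-2-en-1-yl (2R)-2-[(4aS,7S,8R,8aR)-4a-hydroxy-8,8a-dimethyl-7-{[(2Z)-2-methylbut-2-enoyl]oxy}-3-oxo-3,4,4a,5,6,7,8,8a-octahydronaphthalen-2-yl]propanoate | C/C=C(/C)C(=O)O[C@H]1CC[C@]2(O)CC(=O)C([C@@H](C)C(=O)OCC=C)=C[C@]2(C)[C@H]1C | intermediate
21 | (2R)-2-[(4aS,7S,8R,8aR)-4a-hydroxy-8,8a-dimethyl-7-{[(2Z)-2-methylbut-2-enoyl]oxy}-3-oxo-3,4,4a,5,6,7,8,8a-octahydronaphthalen-2-yl]propanoic acid | C/C=C(/C)C(=O)O[C@H]1CC[C@]2(O)CC(=O)C([C@@H](C)C(=O)O)=C[C@]2(C)[C@H]1C | target

**Step count**

Total steps: 13. Longest linear sequence: 11 (steps 1–4 and 7–13); steps 5–6 form the side branch.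

**Three steps most likely to fail**

Step 8. What may go wrong: alkene equilibration that is too slow relative to β-elimination of the tertiary hydroxyl, or a competing bridged aldol, so that material does not funnel into the cis-ketol. Fallback (sets out from 12, returns at 14): the three events are separated. DBU in CH2Cl2 at 0 °C opens 12 to (2R)-3-acetyl-4-[(6R,7R)-6,7-dimethyl-8-oxo-1,4-dioxaspiro[4.5]decan-7-yl]-2-methylbut-3-enoic acid F1 as an isolable E/Z mixture. Irradiation at 365 nm in MeCN (photochemical E→Z isomerisation of the enone) should enrich (2R,3Z)-3-acetyl-4-[(6R,7R)-6,7-dimethyl-8-oxo-1,4-dioxaspiro[4.5]decan-7-yl]-2-methylbut-3-enoic acid F2. F2 is then ketolised at −40 °C with KOtBu (2.2 equiv) in THF to give 14.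

Step 3. What may go wrong: low conversion or poor facial selectivity in methyl transfer to a hindered α-methyl enone flanked by the ketal, or retro-aldol loss of formaldehyde on work-up. Fallback (sets out from 1, returns at 5): the asymmetric addition is moved to the unhindered enone. Me2Zn, Cu(OTf)2 (2 mol %) and a chiral phosphoramidite in toluene at −30 °C, then Me3SiOTf, give (6R)-6-methyl-8-(trimethylsilyloxy)-1,4-dioxaspiro[4.5]dec-7-ene F3. MeLi then MeI gives (6R)-6,7-dimethyl-1,4-dioxaspiro[4.5]decan-8-one F4. Equilibrating silylation (Me3SiCl, NaI, Et3N) gives (6R)-6,7-dimethyl-8-(trimethylsilyloxy)-1,4-dioxaspiro[4.5]dec-7-ene F5. MeLi then monomeric CH2O at −78 °C gives 5.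

Step 7. What may go wrong: slow addition to the neopentyl aldehyde and erosion by the regioisomeric terminal enol silane. Fallback (sets out from 9, returns at 12): the enolate is generated regiospecifically from a halide. Acid-catalysed bromination of 9 (Br2, cat. HBr, AcOH, through the more substituted enol) gives methyl (2S)-3-bromo-2-methyl-4-oxopentanoate F6. Zinc in THF at 0 °C converts F6 into the zinc enolate, which adds to aldehyde 6 in a Reformatsky-type aldol to give 11; this is lactonised with PPTS in toluene as before to give 12.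

**Further compounds**

F1 | step 8 | (2R)-3-acetyl-4-[(6R,7R)-6,7-dimethyl-8-oxo-1,4-dioxaspiro[4.5]decan-7-yl]-2-methylbut-3-enoic acid (E/Z mixture) | O=C1CCC2(OCCO2)[C@H](C)[C@@]1(C)C=C(C(C)=O)[C@@H](C)C(=O)O
F2 | step 8 | (2R,3Z)-3-acetyl-4-[(6R,7R)-6,7-dimethyl-8-oxo-1,4-dioxaspiro[4.5]decan-7-yl]-2-methylbut-3-enoic acid | O=C1CCC2(OCCO2)[C@H](C)[C@@]1(C)/C=C(\C(C)=O)[C@@H](C)C(=O)O
F3 | step 3 | (6R)-6-methyl-8-(trimethylsilyloxy)-1,4-dioxaspiro[4.5]dec-7-ene | C[Si](C)(C)OC1=C[C@@H](C)C2(OCCO2)CC1
F4 | step 3 | (6R)-6,7-dimethyl-1,4-dioxaspiro[4.5]decan-8-one (mixture at C7) | O=C1CCC2(OCCO2)[C@H](C)C1C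
F5 | step 3 | (6R)-6,7-dimethyl-8-(trimethylsilyloxy)-1,4-dioxaspiro[4.5]dec-7-ene | C[Si](C)(C)OC1=C(C)[C@@H](C)C2(OCCO2)CC1
F6 | step 7 | methyl (2S)-3-bromo-2-methyl-4-oxopentanoate (mixture at C3) | CC(=O)C(Br)[C@@H](C)C(=O)OC
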